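**Retrosynthetic overview**

1. Target 23 ⇐ 22 (unmask the C14 aldehyde) ⇐ 21 by ring-closing metathesis at C4=C5; the ten-membered ring is formed last.
2. 21 ⇐ 12 + 20 by Nozaki–Hiyama–Kishi coupling (C9–C10), which sets C9 and brings in the Z C1=C10 olefin.
3. 12 ⇐ 7 by ozonolysis of the cyclopentene (C5=C9), lactol-controlled differentiation of the two aldehydes, methylenation and a lactol-to-γ-lactone switch.
4. 7 ⇐ meso-diol 5 by enantioselective acylation with the natural (S)-2-methylbutanoyl group; 5 ⇐ racemic 4 by Luche reduction.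
5. 4 ⇐ 3 by Piancatelli rearrangement (furan → cyclopentenone, C7–C8 bond, trans) of the furfural/methyl acrylate Baylis–Hillman adduct. Ring order: furan → cyclopentene → oxolane lactol → γ-lactone → ten-membered carbocycle.

Assumption: atom labels C1–C15 follow germacrane numbering (lactone C12–O–C6); 4 is racemic and drawn as one enantiomer; the catalyst enantiomer in step 4 is taken as the one that acylates the (S)-configured carbinol of 5.

**Route**

Step 1
Reactants: 1 furfural; 2 methyl acrylate
Product: 3 methyl 2-[furan-2-yl(hydroxy)methyl]prop-2-enoate (racemic)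
Conditions: DABCO (0.5 equiv), neat, rt, 48 h
Reagents that add atoms: none
Why: Morita–Baylis–Hillman reaction of an activated heteroaryl aldehyde, joining C7 to C11 with C12 and C13 already at their final oxidation level; the racemic carbinol centre is of no consequence because steps 2–3 converge on a meso compound.

Step 2
Reactants: 3 methyl 2-[furan-2-yl(hydroxy)methyl]prop-2-enoate
Product: 4 methyl 2-[(1RS,2SR)-2-hydroxy-5-oxocyclopent-3-en-1-yl]prop-2-enoate
Conditions: Dy(OTf)3 (10 mol %), t-BuOH/H2O 5:1, 80 °C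
Reagents that add atoms: water, O
Why: Proposed new method: acid ionises the furylcarbinol to the furfuryl cation, water adds at furan C5, the ring opens to a hydroxypentadienyl cation and conrotatory 4π closure forms the C7–C8 bond with the hydroxyl trans to the side chain; the closest known reaction is the Dy(OTf)3-catalysed Piancatelli rearrangement of alkyl- and aryl-substituted 2-furylcarbinols, and the acrylate should be tolerated because allylic (SN2') hydration of the cation is reversible whereas the electrocyclisation is not.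

Step 3
Reactants: 4 methyl 2-[(1RS,2SR)-2-hydroxy-5-oxocyclopent-3-en-1-yl]prop-2-enoate
Product: 5 methyl 2-[(1r,2R,5S)-2,5-dihydroxycyclopent-3-en-1-yl]prop-2-enoate (meso)
Conditions: NaBH4, CeCl3·7H2O, MeOH, −78 °C
Reagents that add atoms: none
Why: Luche 1,2-reduction in which the small hydride attacks anti to the ring hydroxyl (as with 4-oxygenated cyclopentenones), giving the cis-1,3-diol with both hydroxyls trans to the side chain, so both enantiomers of 4 converge on one meso diol; the epimeric alcohol lactonises onto the cis acrylate and is removed by chromatography.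

Step 4
Reactants: 5 meso diol; 6 (2S)-2-methylbutanoic anhydride
Product: 7 methyl 2-[(1S,2R,5S)-2-hydroxy-5-{[(2S)-2-methylbutanoyl]oxy}cyclopent-3-en-1-yl]prop-2-enoate
Conditions: 6 (1.0 equiv), (S)-benzotetramisole (5 mol %), i-Pr2NEt, CHCl3, −20 °C
Reagents that add atoms: none
Why: Enantioselective acyl transfer (isothiourea-catalysed desymmetrisation of a meso allylic diol) that distinguishes the enantiotopic carbinols, fixing the absolute configuration of C6, C7 and C8 while installing the natural ester on O8; over-acylation of the minor monoester upgrades the ee.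

Step 5
Reactants: 7 cyclopentene monoester
Product: 10 methyl 2-[(2S,3S,4R,5RS)-2-formyl-5-hydroxy-4-{[(2S)-2-methylbutanoyl]oxy}oxolan-3-yl]prop-2-enoate, via secondary ozonide 8 (not isolated), via hydroxy dialdehyde 9 (not isolated)
Conditions: O3, CH2Cl2, −78 °C; then Me2S, −78 °C → rt
Reagents that add atoms: ozone, [O-][O+]=O
Why: Ozonolysis, in which the strained electron-rich ring alkene reacts far faster than the electron-poor acrylate; after reduction the free 6-OH captures the C9 aldehyde as a five-membered lactol, so only the C5 aldehyde stays free and no stereocentre is touched.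

Step 6
Reactants: 10 formyl lactol
Product: 11 methyl 2-[(2R,3S,4R,5RS)-2-ethenyl-5-hydroxy-4-{[(2S)-2-methylbutanoyl]oxy}oxolan-3-yl]prop-2-enoate
Conditions: Zn, CH2Br2, TiCl4 (pre-formed reagent), THF/CH2Cl2, 0 °C
Reagents that add atoms: dibromomethane, BrCBr
Why: Takai–Lombardo methylenation, whose non-basic zinc/titanium methylene reagent olefinates the free aldehyde without epimerising C6 and leaves the esters and the lactol untouched.

Step 7
Reactants: 11 vinyl lactol
Product: 12 (1R)-1-[(2R,3S)-2-ethenyl-4-methylidene-5-oxooxolan-3-yl]-2-oxoethyl (2S)-2-methylbutanoate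
Conditions: PPTS (20 mol %), PhMe, 60 °C, 4 Å MS
Reagents that add atoms: none
Why: Acid-catalysed lactol-to-lactone switch (intramolecular transesterification) in which the 6-OH closes onto the methyl ester to give the trans-disubstituted α-methylene-γ-butyrolactone and releases the C9 aldehyde, driven by loss of methanol with all configurations retained.

Step 8
Reactants: 13 prop-2-yn-1-ol; 14 but-3-en-1-ylmagnesium bromide
Product: 16 2-methylidenehex-5-en-1-ol, via alkenylmagnesium alkoxide 15 (not isolated)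
Conditions: 14 (2.5 equiv), CuI (10 mol %), THF, 0 °C → reflux; then aq. NH4Cl
Reagents that add atoms: none
Why: Duboudin copper-catalysed carbomagnesiation of propargyl alcohol, delivering the alkyl group to the internal alkyne carbon, and protonolysis gives the 2-substituted allyl alcohol (C15, C4, C3, C2, C1).

Step 9
Reactants: 16 2-methylidenehex-5-en-1-ol; 17 (2E)-but-2-enal
Product: 18 (2E)-6-(hydroxymethyl)hepta-2,6-dienal
Conditions: 17 (5 equiv), second-generation Grubbs catalyst (3 mol %), CH2Cl2, 40 °C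
Reagents that add atoms: none
Why: Olefin cross-metathesis in which only the monosubstituted alkene reacts with the enal partner (the 1,1-disubstituted olefin is inert here), giving the thermodynamically favoured E-enal.

Step 10
Reactants: 18 (2E)-6-(hydroxymethyl)hepta-2,6-dienal
Product: 19 (2Z)-6-(hydroxymethyl)-2-iodohepta-2,6-dienal
Conditions: I2, DMAP (20 mol %), K2CO3, THF/H2O 1:1, rt
Reagents that add atoms: iodine, II
Why: Amine-catalysed α-iodination of an enal (conjugate addition of DMAP, iodination of the enolate, elimination), which gives the Z-iodoenal with iodine cis to the chain and the formyl group trans to it.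

Step 11
Reactants: 19 (2Z)-6-(hydroxymethyl)-2-iodohepta-2,6-dienal
Product: 20 (5Z)-6-iodo-7,7-dimethoxy-2-methylidenehept-5-en-1-ol
Conditions: HC(OMe)3, CeCl3·7H2O (10 mol %), MeOH, rt
Reagents that add atoms: trimethyl orthoformate, COC(OC)OC
Why: Mild Lewis-acid acetalisation masks the aldehyde (future C14) so that the organochromium step sees only one aldehyde.

Step 12
Reactants: 12 lactone aldehyde; 20 iodo acetal
Product: 21 (1R,2S,3E)-3-(dimethoxymethyl)-1-[(2R,3S)-2-ethenyl-4-methylidene-5-oxooxolan-3-yl]-2-hydroxy-7-(hydroxymethyl)octa-3,7-dien-1-yl (2S)-2-methylbutanoate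
Conditions: CrCl2 (6 equiv), NiCl2 (2 mol %), DMSO, rt
Reagents that add atoms: none
Why: Nozaki–Hiyama–Kishi coupling in which the alkenylchromium species adds only to the aldehyde with retention of olefin geometry (C9 cis to C2), and polar Felkin–Anh control by the α-acyloxy group gives the 8,9-anti carbinol (9S); the minor epimer is separated.

Step 13
Reactants: 21 acyclic tetraene
Product: 22 (3aS,4R,5S,6E,10E,11aR)-6-(dimethoxymethyl)-5-hydroxy-10-(hydroxymethyl)-3-methylidene-2-oxo-2,3,3a,4,5,8,9,11a-octahydrocyclodeca[b]furan-4-yl (2S)-2-methylbutanoate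
Conditions: second-generation Grubbs catalyst (15 mol %), PhMe (1 mM), 80 °C
Reagents that add atoms: none
Why: Ring-closing metathesis between the vinyl group on C6 and the 1,1-disubstituted olefin at C4, where the trans-lactone and the Z C1=C10 olefin pre-organise the chain and the ten-membered ring is expected to close to the in-ring cis C4=C5 olefin (CH2OH trans to C6).

Step 14
Reactants: 22 macrocyclic dimethyl acetal
Product: 23 (3aS,4R,5S,6E,10E,11aR)-6-formyl-5-hydroxy-10-(hydroxymethyl)-3-methylidene-2-oxo-2,3,3a,4,5,8,9,11a-octahydrocyclodeca[b]furan-4-yl (2S)-2-methylbutanoate (CNP0331447.11)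
Conditions: PPTS (cat.), acetone/H2O 9:1, rt
Reagents that add atoms: water, O
Why: Acid-catalysed hydrolysis of a conjugated dimethyl acetal, mild enough for the α-methylene lactone, the ester and the allylic alcohols, and it touches no stereocentre.

**Compound list**

1 | furfural (furan-2-carbaldehyde) | O=Cc1ccco1 | starting material
2 | methyl acrylate | C=CC(=O)OC | starting material
3 | methyl 2-[furan-2-yl(hydroxy)methyl]prop-2-enoate (racemic) | C=C(C(=O)OC)C(O)c1ccco1 | intermediate
4 | methyl 2-[(1RS,2SR)-2-hydroxy-5-oxocyclopent-3-en-1-yl]prop-2-enoate (racemate, OH trans to side chain; one enantiomer drawn) | C=C(C(=O)OC)[C@H]1C(=O)C=C[C@@H]1O | intermediate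
5 | methyl 2-[(1r,2R,5S)-2,5-dihydroxycyclopent-3-en-1-yl]prop-2-enoate (meso; hydroxyls cis to each other, trans to the acrylate) | C=C(C(=O)OC)[C@H]1[C@H](O)C=C[C@@H]1O | intermediate
6 | (2S)-2-methylbutanoic anhydride | CC[C@H](C)C(=O)OC(=O)[C@@H](C)CC | starting material
7 | methyl 2-[(1S,2R,5S)-2-hydroxy-5-{[(2S)-2-methylbutanoyl]oxy}cyclopent-3-en-1-yl]prop-2-enoate | C=C(C(=O)OC)[C@H]1[C@H](O)C=C[C@@H]1OC(=O)[C@@H](C)CC | intermediate
8 | secondary ozonide of 7: methyl 2-[4-hydroxy-2-{[(2S)-2-methylbutanoyl]oxy}-6,7,8-trioxabicyclo[3.2.1]octan-3-yl]prop-2-enoate (C2–C4 configured as in 7) | C=C(C(=O)OC)[C@H]1[C@H](O)C2OOC(O2)[C@@H]1OC(=O)[C@@H](C)CC | intermediate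
9 | (2R,3S,4S)-4-hydroxy-3-(3-methoxy-3-oxoprop-1-en-2-yl)-1,5-dioxopentan-2-yl (2S)-2-methylbutanoate | C=C(C(=O)OC)[C@@H]([C@H](O)C=O)[C@H](C=O)OC(=O)[C@@H](C)CC | intermediate
10 | methyl 2-[(2S,3S,4R,5RS)-2-formyl-5-hydroxy-4-{[(2S)-2-methylbutanoyl]oxy}oxolan-3-yl]prop-2-enoate (anomer mixture) | C=C(C(=O)OC)[C@H]1[C@@H](C=O)OC(O)[C@@H]1OC(=O)[C@@H](C)CC | intermediate
11 | methyl 2-[(2R,3S,4R,5RS)-2-ethenyl-5-hydroxy-4-{[(2S)-2-methylbutanoyl]oxy}oxolan-3-yl]prop-2-enoate (anomer mixture) | C=C(C(=O)OC)[C@H]1[C@@H](C=C)OC(O)[C@@H]1OC(=O)[C@@H](C)CC | intermediate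
12 | (1R)-1-[(2R,3S)-2-ethenyl-4-methylidene-5-oxooxolan-3-yl]-2-oxoethyl (2S)-2-methylbutanoate | C=C1C(=O)O[C@H](C=C)[C@H]1[C@H](C=O)OC(=O)[C@@H](C)CC | intermediate
13 | prop-2-yn-1-ol | C#CCO | starting material
14 | but-3-en-1-ylmagnesium bromide | C=CCC[Mg]Br | starting material
15 | [(1Z)-2-[(bromomagnesiooxy)methyl]hexa-1,5-dien-1-yl]magnesium bromide | Br[Mg]/C=C(/CCC=C)CO[Mg]Br | intermediate
16 | 2-methylidenehex-5-en-1-ol | C=CCCC(=C)CO | intermediate
17 | (2E)-but-2-enal (crotonaldehyde) | C/C=C/C=O | starting material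
18 | (2E)-6-(hydroxymethyl)hepta-2,6-dienal | O=C/C=C/CCC(=C)CO | intermediate
19 | (2Z)-6-(hydroxymethyl)-2-iodohepta-2,6-dienal | O=C/C(I)=C/CCC(=C)CO | intermediate
20 | (5Z)-6-iodo-7,7-dimethoxy-2-methylidenehept-5-en-1-ol | COC(OC)/C(I)=C/CCC(=C)CO | intermediate
21 | (1R,2S,3E)-3-(dimethoxymethyl)-1-[(2R,3S)-2-ethenyl-4-methylidene-5-oxooxolan-3-yl]-2-hydroxy-7-(hydroxymethyl)octa-3,7-dien-1-yl (2S)-2-methylbutanoate | C=C1C(=O)O[C@H](C=C)[C@H]1[C@@H](OC(=O)[C@@H](C)CC)[C@@H](O)/C(=C\CCC(=C)CO)C(OC)OC | intermediate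
22 | (3aS,4R,5S,6E,10E,11aR)-6-(dimethoxymethyl)-5-hydroxy-10-(hydroxymethyl)-3-methylidene-2-oxo-2,3,3a,4,5,8,9,11a-octahydrocyclodeca[b]furan-4-yl (2S)-2-methylbutanoate | C=C1C(=O)O[C@@H]2/C=C(/CO)CC/C=C(/C(OC)OC)[C@H](O)[C@H](OC(=O)[C@@H](C)CC)[C@@H]12 | intermediate
23 | (3aS,4R,5S,6E,10E,11aR)-6-formyl-5-hydroxy-10-(hydroxymethyl)-3-methylidene-2-oxo-2,3,3a,4,5,8,9,11a-octahydrocyclodeca[b]furan-4-yl (2S)-2-methylbutanoate (germacrane numbering 6R,7S,8R,9S; both ring olefins cis in the ring) | C=C1C(=O)O[C@@H]2/C=C(/CO)CC/C=C(/C=O)[C@H](O)[C@H](OC(=O)[C@@H](C)CC)[C@@H]12 | target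

**Step count and risks**

Total step count: 14. Longest linear sequence: 10 steps (steps 1–7, then 12–14, from furfural); the side branch (steps 8–11) is 4 steps.

Steps most likely to fail:

Step 2 (Piancatelli rearrangement of an acrylate-bearing carbinol). The conjugated, electron-poor vinyl group may divert the cation, or the product may isomerise into conjugation. The fallback removes the vinyl group during the rearrangement. It sets out from 3: conjugate addition of thiophenol (Et3N cat.) gives methyl 2-[furan-2-yl(hydroxy)methyl]-3-(phenylsulfanyl)propanoate F1, an ordinary alkyl-substituted furylcarbinol. The same Dy(OTf)3 rearrangement then gives methyl 2-[(1RS,2SR)-2-hydroxy-5-oxocyclopent-3-en-1-yl]-3-(phenylsulfanyl)propanoate F2. Oxidation with NaIO4 gives the sulfoxide methyl 2-[(1RS,2SR)-2-hydroxy-5-oxocyclopent-3-en-1-yl]-3-(phenylsulfinyl)propanoate F3. Warming in toluene (90 °C) causes syn-elimination, which restores the acrylate, and the route is rejoined at 4.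

Step 4 (catalytic desymmetrising acylation with a branched chiral anhydride). Selectivity between the enantiotopic carbinols may be low. The fallback uses an enzyme for the symmetry breaking and adds the natural ester afterwards. It sets out from 5: lipase from Pseudomonas cepacia with vinyl acetate acetylates the (R)-configured carbinol to give methyl 2-[(1R,2R,5S)-2-(acetyloxy)-5-hydroxycyclopent-3-en-1-yl]prop-2-enoate F4. Esterification of the remaining hydroxyl with (2S)-2-methylbutanoic acid (DCC, DMAP) gives methyl 2-[(1S,2R,5S)-2-(acetyloxy)-5-{[(2S)-2-methylbutanoyl]oxy}cyclopent-3-en-1-yl]prop-2-enoate F5. Hydrolysis of the acetate with the same lipase in pH 7 buffer leads back to 7.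

Step 13 (ring-closing metathesis to a ten-membered ring with a trisubstituted olefin). Oligomerisation or a wrong olefin geometry is possible. The fallback forms C4=C5 intermolecularly and closes the ring at C9–C10 instead. It sets out from 11 and 20: cross-metathesis (second-generation Grubbs catalyst, excess 20, separation of olefin isomers) gives methyl 2-[(2R,3S,4R,5RS)-5-hydroxy-2-[(1E,5Z)-2-(hydroxymethyl)-6-iodo-7,7-dimethoxyhepta-1,5-dien-1-yl]-4-{[(2S)-2-methylbutanoyl]oxy}oxolan-3-yl]prop-2-enoate F6. The PPTS lactol-to-lactone switch of step 7 gives (1R)-1-[(2R,3S)-2-[(1E,5Z)-2-(hydroxymethyl)-6-iodo-7,7-dimethoxyhepta-1,5-dien-1-yl]-4-methylidene-5-oxooxolan-3-yl]-2-oxoethyl (2S)-2-methylbutanoate F7. An intramolecular Nozaki–Hiyama–Kishi reaction (CrCl2, NiCl2, DMSO, high dilution) then closes the ring, returning to the route at 22.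

**Further compounds**

F1 | step 2 | methyl 2-[furan-2-yl(hydroxy)methyl]-3-(phenylsulfanyl)propanoate | COC(=O)C(CSc1ccccc1)C(O)c1ccco1
F2 | step 2 | methyl 2-[(1RS,2SR)-2-hydroxy-5-oxocyclopent-3-en-1-yl]-3-(phenylsulfanyl)propanoate | COC(=O)C(CSc1ccccc1)[C@H]1C(=O)C=C[C@@H]1O
F3 | step 2 | methyl 2-[(1RS,2SR)-2-hydroxy-5-oxocyclopent-3-en-1-yl]-3-(phenylsulfinyl)propanoate | COC(=O)C(CS(=O)c1ccccc1)[C@H]1C(=O)C=C[C@@H]1O
F4 | step 4 | methyl 2-[(1R,2R,5S)-2-(acetyloxy)-5-hydroxycyclopent-3-en-1-yl]prop-2-enoate | C=C(C(=O)OC)[C@H]1[C@H](OC(C)=O)C=C[C@@H]1O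
F5 | step 4 | methyl 2-[(1S,2R,5S)-2-(acetyloxy)-5-{[(2S)-2-methylbutanoyl]oxy}cyclopent-3-en-1-yl]prop-2-enoate | C=C(C(=O)OC)[C@H]1[C@H](OC(C)=O)C=C[C@@H]1OC(=O)[C@@H](C)CC
F6 | step 13 | methyl 2-[(2R,3S,4R,5RS)-5-hydroxy-2-[(1E,5Z)-2-(hydroxymethyl)-6-iodo-7,7-dimethoxyhepta-1,5-dien-1-yl]-4-{[(2S)-2-methylbutanoyl]oxy}oxolan-3-yl]prop-2-enoate | C=C(C(=O)OC)[C@H]1[C@@H](/C=C(/CO)CC/C=C(\I)C(OC)OC)OC(O)[C@@H]1OC(=O)[C@@H](C)CC
F7 | step 13 | (1R)-1-[(2R,3S)-2-[(1E,5Z)-2-(hydroxymethyl)-6-iodo-7,7-dimethoxyhepta-1,5-dien-1-yl]-4-methylidene-5-oxooxolan-3-yl]-2-oxoethyl (2S)-2-methylbutanoate | C=C1C(=O)O[C@H](/C=C(/CO)CC/C=C(\I)C(OC)OC)[C@H]1[C@H](C=O)OC(=O)[C@@H](C)CC
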